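**Assumptions.** Locants are germacrane numbers: lactone O on C6, ring fusion C6/C7, angelate on C8, 2‑methylbutanoate on C9, C14 = CHO on C10, C15 = CH2OH on C4, C11(=C13H2)–C12(=O) the lactone carbons. The SMILES is read as 6R,7S,8S,9R with a (2R)‑2‑methylbutanoate, and with C3/C6 cis across C4=C5 and C2/C9 cis across C1=C10. (R)‑2‑Methylbutanoic acid, angelic acid and (E)‑3‑(tributylstannyl)prop‑2‑en‑1‑ol are bought.

**Retrosynthetic overview**
1. Target 31 ⇐ macrolactone 28 by C14–OH unmasking/oxidation and C15–O desilylation.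
2. 28 ⇐ acyclic (2Z,6Z)-farnesane-type aldehyde 26 in one pot: first the ten-membered carbocycle by C6–C7 closure (the farnesyl C1–C10 bond of germacrene A synthase), then the γ-lactone by C6–O attack on C12.
3. 26 ⇐ allylsilane diester 25 ⇐ Sharpless epoxide 16: acid opening at C9 with inversion, Wittig at C7, angeloylation at C8.
4. Dienol 15 ⇐ B-alkyl Suzuki coupling (C3–C4) of triene 8 with vinyl iodide 13.
5. 8 ⇐ acrolein by iodo-Wittig, reduction and Stille coupling; 13 ⇐ but-2-yne-1,4-diol by Red-Al/I2.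

**Route**

Step 1
Reactants: 1 ethyl (triphenyl-λ5-phosphanylidene)acetate; 2 acrolein
Product: 4 ethyl (2Z)-2-iodopenta-2,4-dienoate, via iodo ylide 3 (not isolated)
Conditions: NIS (1.05 equiv), CH2Cl2, −20 °C; then 2, 0 °C→rt
Reagents that add atoms: N-iodosuccinimide, O=C1CCC(=O)N1I
Why: One-pot halogenation–Wittig olefination; the stabilised iodo ylide puts the ester trans to the vinyl group, so iodine (the future C9 site) is cis to the future C2 and the ester carbon (C14) is trans.

Step 2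
Reactants: 4 ethyl (2Z)-2-iodopenta-2,4-dienoate
Product: 5 (2Z)-2-iodopenta-2,4-dien-1-ol
Conditions: DIBAL-H (2.2 equiv), CH2Cl2, −78→0 °C; Rochelle salt
Reagents that add atoms: none
Why: DIBAL-H 1,2-reduction of the enoate gives the allylic alcohol (C14–OH) without touching the vinyl iodide or the olefin geometry.

Step 3
Reactants: 5 (2Z)-2-iodopenta-2,4-dien-1-ol
Product: 6 TBS ether of 5
Conditions: TBSCl, imidazole, CH2Cl2, 0 °C→rt
Reagents that add atoms: tert-butyldimethylsilyl chloride, CC(C)(C)[Si](C)(C)Cl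
Why: Standard silylation masks C14–OH, so that the only free allylic alcohol later is the one at C7.

Step 4
Reactants: 6 TBS ether of 5; 7 (2E)-3-(tributylstannyl)prop-2-en-1-ol
Product: 8 (2E,4E)-4-(TBSO-methyl)hepta-2,4,6-trien-1-ol
Conditions: Pd2(dba)3 (2.5 mol%), AsPh3, CuI (10 mol%), NMP, rt (kept ≤40 °C)
Reagents that add atoms: none
Why: Stille coupling with retention at both sp2 carbons places C9 cis to C2 on the C1=C10 olefin and installs the (E)-allylic alcohol C7–C8=C9; mild temperature avoids 6π-electrocyclisation of the cis-triene.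

Step 5
Reactants: 9 but-2-yne-1,4-diol
Product: 10 4-(TBDPS-oxy)but-2-yn-1-ol
Conditions: TBDPSCl (0.3 equiv), imidazole, DMF, 0 °C (diol in excess)
Reagents that add atoms: tert-butyldiphenylsilyl chloride, CC(C)(C)[Si](Cl)(c1ccccc1)c1ccccc1
Why: Statistical monosilylation of a cheap symmetric diol differentiates C15–O (silylated) from C6–O (free).

Step 6
Reactants: 10 4-(TBDPS-oxy)but-2-yn-1-ol
Product: 12 (2Z)-4-(TBDPS-oxy)-3-iodobut-2-en-1-ol, via cyclic vinylalanate 11 (not isolated)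
Conditions: Red-Al (1.6 equiv), THF, 0 °C→rt; EtOAc; then I2, −78→0 °C
Reagents that add atoms: iodine, II
Why: Hydroxyl-directed trans-hydroalumination (Corey-type; H to C5, Al to C4) followed by iododealumination with retention gives the vinyl iodide with C6 cis to the position that will take C3.

Step 7
Reactants: 12 (2Z)-4-(TBDPS-oxy)-3-iodobut-2-en-1-ol
Product: 13 TES ether of 12
Conditions: TESCl, imidazole, CH2Cl2, 0 °C
Reagents that add atoms: chlorotriethylsilane, CC[Si](Cl)(CC)CC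
Why: Standard silylation; the primary TES ether is the one silyl group that Swern conditions later convert directly into the C6 aldehyde.

Step 8
Reactants: 8 (2E,4E)-4-(TBSO-methyl)hepta-2,4,6-trien-1-ol; 13 TES ether of 12
Product: 15 acyclic trienol (C7–OH), via B-alkyl-9-BBN adduct 14 (not isolated)
Conditions: 9-BBN (1.5 equiv), THF, 0 °C→rt; then 13, PdCl2(dppf) (5 mol%), AsPh3, Cs2CO3, DMF/H2O, rt
Reagents that add atoms: none
Why: 9-BBN hydroborates only the terminal monosubstituted vinyl group (boron on C3) and the B-alkyl Suzuki–Miyaura coupling forms C3–C4 with retention of the vinyl iodide geometry (C3 cis to C6).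

Step 9
Reactants: 15 acyclic trienol (C7–OH)
Product: 16 (8S,9S)-epoxy alcohol
Conditions: Ti(OiPr)4 (10 mol%), L-(+)-diethyl tartrate (12 mol%), t-BuOOH, 4 Å MS, CH2Cl2, −20 °C
Reagents that add atoms: tert-butyl hydroperoxide, CC(C)(C)OO
Why: Sharpless asymmetric epoxidation acts only on the olefin of the single free allylic alcohol, and L-(+)-tartrate gives the (2S,3S) trans-epoxy alcohol, which sets C8 (S) directly and C9 for inversion.

Step 10
Reactants: 16 (8S,9S)-epoxy alcohol; 17 (2R)-2-methylbutanoic acid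
Product: 18 (8S,9R)-7,8-diol 9-(2R)-2-methylbutanoate
Conditions: Ti(OiPr)4 (1.5 equiv), 17 (1.5 equiv), CH2Cl2, 0 °C→rt
Reagents that add atoms: none
Why: Titanium-mediated C3-selective opening of a 2,3-epoxy alcohol by a carboxylic acid is an SN2 attack at the allylic C9 with inversion, which gives 9R with its ester in place and leaves C8–OH (S) free.

Step 11
Reactants: 1 ethyl (triphenyl-λ5-phosphanylidene)acetate; 19 (iodomethyl)trimethylsilane
Product: 20 ethyl 2-(triphenyl-λ5-phosphanylidene)-3-(trimethylsilyl)propanoate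
Conditions: 1 (2.0 equiv), 19 (1.0 equiv), EtOAc, reflux; filter off the phosphonium salt
Reagents that add atoms: none
Why: C-alkylation of a stabilised ylide followed by transylidation (the second equivalent of 1 is the base) gives the silylmethyl ylide.

Step 12
Reactants: 18 (8S,9R)-7,8-diol 9-(2R)-2-methylbutanoate; 20 ethyl 2-(triphenyl-λ5-phosphanylidene)-3-(trimethylsilyl)propanoate
Product: 22 γ-hydroxy enoate allylsilane (C8–OH), via hydroxy aldehyde 21 (not isolated)
Conditions: TEMPO (10 mol%), PhI(OAc)2 (1.1 equiv), CH2Cl2, rt; then 20 (1.5 equiv), 40 °C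
Reagents that add atoms: none
Why: TEMPO/PhI(OAc)2 oxidises the primary alcohol selectively and the in situ Wittig reaction of the α-hydroxy aldehyde with the stabilised ylide gives the C7=C11 olefin with CO2Et trans to C8, without base that could move the C9 ester.

Step 13
Reactants: 22 γ-hydroxy enoate allylsilane (C8–OH); 23 angelic acid
Product: 25 allylsilane diester (C8 angelate), via mixed anhydride 24 (not isolated)
Conditions: 23 (3 equiv), 2,4,6-trichlorobenzoyl chloride (3 equiv), Et3N, PhMe, rt; then 22, DMAP, 60 °C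
Reagents that add atoms: none
Why: Yamaguchi-type esterification through the preformed mixed anhydride acylates the hindered C8–OH with retention and keeps the (Z)-geometry of the angelate.

Step 14
Reactants: 25 allylsilane diester (C8 angelate)
Product: 26 seco-aldehyde (C6 enal)
Conditions: (COCl)2 (4 equiv), DMSO (8 equiv), CH2Cl2, −78→−30 °C; Et3N, −78→0 °C
Reagents that add atoms: none
Why: Under Swern conditions a primary TES ether is cleaved and oxidised directly to the aldehyde while TBS and TBDPS ethers survive, which gives the (E)-enal without a separate deprotection.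

Step 15
Reactants: 26 seco-aldehyde (C6 enal)
Product: 28 macrolactone (C14–OTBS and C15–OTBDPS), via hydroxy ester 27 (not isolated)
Conditions: BF3·OEt2 (3 equiv), CH2Cl2 (1 mM, slow addition of 26), −78→−30 °C; aq NaHCO3; crude 27, PPTS, PhH, 50 °C
Reagents that add atoms: none
Why: Proposed new method: BF3 activates the C6 enal as an allyl-cation-like oxocarbenium and the C7=C11 π bond attacks it anti to the C–Si bond (SE2′, silicon standing in for the proton lost in the enzymatic farnesyl C1–C10 closure); with H8 eclipsing the olefin (A1,3 strain against CH2SiMe3), C9 anti to the forming bond and the angelate outside, this should give 7S relative to 8S, an antiperiplanar open transition state of the kind that gives trans-fused lactones in small-ring versions should give 6R, and the C6 hydroxyl then closes onto the C12 ester; the closest known reactions are the Lewis-acid cyclisation of ω-formyl 2-(silylmethyl)alk-2-enoates to five- to eight-membered-ring-fused α-methylene-γ-lactones and BF3-promoted allylstannane–aldehyde macrocyclisations to ten- to fourteen-membered rings.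

Step 16
Reactants: 28 macrolactone (C14–OTBS and C15–OTBDPS)
Product: 29 C14 alcohol
Conditions: HF·pyridine, pyridine, THF, 0 °C
Reagents that add atoms: none
Why: Buffered HF·pyridine removes the primary TBS ether much faster than the primary TBDPS ether.

Step 17
Reactants: 29 C14 alcohol
Product: 30 C14 aldehyde
Conditions: MnO2 (20 equiv), CH2Cl2, rt
Reagents that add atoms: none
Why: MnO2 oxidises the only free allylic alcohol to the enal, whose CHO is already trans to C2 as in the target.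

Step 18
Reactants: 30 C14 aldehyde
Product: 31 target (CNP0290361.1)
Conditions: HF·pyridine (excess), THF, rt
Reagents that add atoms: none
Why: Fluoride-mediated cleavage of the TBDPS ether under mildly acidic conditions frees C15–OH without touching the enal, the esters or the α-methylene lactone.

**Compound list**

1 | ethyl (triphenyl-λ5-phosphanylidene)acetate | CCOC(=O)C=P(c1ccccc1)(c1ccccc1)c1ccccc1 | starting material
2 | acrolein (prop-2-enal) | C=CC=O | starting material
3 | ethyl iodo(triphenyl-λ5-phosphanylidene)acetate (iodo ylide) | CCOC(=O)C(I)=P(c1ccccc1)(c1ccccc1)c1ccccc1 | intermediate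
4 | ethyl (2Z)-2-iodopenta-2,4-dienoate | C=C/C=C(\I)C(=O)OCC | intermediate
5 | (2Z)-2-iodopenta-2,4-dien-1-ol | C=C/C=C(\I)CO | intermediate
6 | tert-butyl{[(2Z)-2-iodopenta-2,4-dien-1-yl]oxy}dimethylsilane (TBS ether of 5) | C=C/C=C(\I)CO[Si](C)(C)C(C)(C)C | intermediate
7 | (2E)-3-(tributylstannyl)prop-2-en-1-ol | CCCC[Sn](CCCC)(CCCC)/C=C/CO | starting material
8 | (2E,4E)-4-{[(tert-butyldimethylsilyl)oxy]methyl}hepta-2,4,6-trien-1-ol (C9 cis to C2 across C10=C1) | C=C/C=C(/CO[Si](C)(C)C(C)(C)C)\C=C\CO | intermediate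
9 | but-2-yne-1,4-diol | OCC#CCO | starting material
10 | 4-[(tert-butyldiphenylsilyl)oxy]but-2-yn-1-ol | OCC#CCO[Si](c1ccccc1)(c1ccccc1)C(C)(C)C | intermediate
11 | sodium cyclic vinylalanate from 10 (2,5-dihydro-1,2-oxaluminole ate complex, Al on C4) | [Na+].COCCO[Al-]1(OCCOC)OCC=C1CO[Si](c2ccccc2)(c2ccccc2)C(C)(C)C | intermediate
12 | (2Z)-4-[(tert-butyldiphenylsilyl)oxy]-3-iodobut-2-en-1-ol | OC/C=C(/CO[Si](c1ccccc1)(c1ccccc1)C(C)(C)C)I | intermediate
13 | (2Z)-4-[(tert-butyldiphenylsilyl)oxy]-3-iodo-1-[(triethylsilyl)oxy]but-2-ene (TES ether of 12) | CC[Si](CC)(CC)OC/C=C(/CO[Si](c1ccccc1)(c1ccccc1)C(C)(C)C)I | intermediate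
14 | B-alkyl-9-BBN adduct of 8 (boron on C3) | OC/C=C/C(CO[Si](C)(C)C(C)(C)C)=C\CCB1C2CCCC1CCC2 | intermediate
15 | (2E,4E,8E)-4-(TBSO-methyl)-8-(TBDPSO-methyl)-10-(TESO)deca-2,4,8-trien-1-ol (C7–OH; C9 cis to C2; C3 cis to C6) | CC[Si](CC)(CC)OC/C=C(/CO[Si](c1ccccc1)(c1ccccc1)C(C)(C)C)CC/C=C(/CO[Si](C)(C)C(C)(C)C)\C=C\CO | intermediate
16 | (8S,9S)-8,9-epoxide of 15 ((2S,3S)-trans-epoxy alcohol) | CC[Si](CC)(CC)OC/C=C(/CO[Si](c1ccccc1)(c1ccccc1)C(C)(C)C)CC/C=C(/CO[Si](C)(C)C(C)(C)C)[C@@H]2O[C@H]2CO | intermediate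
17 | (2R)-2-methylbutanoic acid | CC[C@@H](C)C(=O)O | starting material
18 | (8S,9R)-7,8-diol with C9 (2R)-2-methylbutanoate | CC[Si](CC)(CC)OC/C=C(/CO[Si](c1ccccc1)(c1ccccc1)C(C)(C)C)CC/C=C(/CO[Si](C)(C)C(C)(C)C)[C@@H](OC(=O)[C@H](C)CC)[C@@H](O)CO | intermediate
19 | (iodomethyl)trimethylsilane | C[Si](C)(C)CI | starting material
20 | ethyl 2-(triphenyl-λ5-phosphanylidene)-3-(trimethylsilyl)propanoate | CCOC(=O)C(C[Si](C)(C)C)=P(c1ccccc1)(c1ccccc1)c1ccccc1 | intermediate
21 | C7 aldehyde of 18 (α-hydroxy aldehyde; C8 and C9 unchanged in space) | CC[Si](CC)(CC)OC/C=C(/CO[Si](c1ccccc1)(c1ccccc1)C(C)(C)C)CC/C=C(/CO[Si](C)(C)C(C)(C)C)[C@@H](OC(=O)[C@H](C)CC)[C@@H](O)C=O | intermediate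
22 | γ-hydroxy enoate allylsilane: ethyl 2-[(trimethylsilyl)methyl]alk-2-enoate with CO2Et trans to C8; 8S-OH; 9R ester | CC[Si](CC)(CC)OC/C=C(/CO[Si](c1ccccc1)(c1ccccc1)C(C)(C)C)CC/C=C(/CO[Si](C)(C)C(C)(C)C)[C@@H](OC(=O)[C@H](C)CC)[C@@H](O)/C=C(\C[Si](C)(C)C)C(=O)OCC | intermediate
23 | angelic acid ((2Z)-2-methylbut-2-enoic acid) | C/C=C(/C)C(=O)O | starting material
24 | angelic 2,4,6-trichlorobenzoic anhydride | C/C=C(/C)C(=O)OC(=O)c1c(Cl)cc(Cl)cc1Cl | intermediate
25 | allylsilane diester: 22 with C8 angelate (8S,9R; C6–OTES) | CC[Si](CC)(CC)OC/C=C(/CO[Si](c1ccccc1)(c1ccccc1)C(C)(C)C)CC/C=C(/CO[Si](C)(C)C(C)(C)C)[C@@H](OC(=O)[C@H](C)CC)[C@@H](OC(=O)/C(C)=C\C)/C=C(\C[Si](C)(C)C)C(=O)OCC | intermediate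
26 | seco-aldehyde: 25 with C6 as the (E)-enal CHO (C3 cis to CHO) | O=C/C=C(/CO[Si](c1ccccc1)(c1ccccc1)C(C)(C)C)CC/C=C(/CO[Si](C)(C)C(C)(C)C)[C@@H](OC(=O)[C@H](C)CC)[C@@H](OC(=O)/C(C)=C\C)/C=C(\C[Si](C)(C)C)C(=O)OCC | intermediate
27 | (6R,7S,8S,9R)-ten-membered hydroxy ester: C6–OH; C7 bears C(=CH2)CO2Et | O[C@@H]1/C=C(/CO[Si](c2ccccc2)(c2ccccc2)C(C)(C)C)CC/C=C(/CO[Si](C)(C)C(C)(C)C)[C@@H](OC(=O)[C@H](C)CC)[C@@H](OC(=O)/C(C)=C\C)[C@H]1C(=C)C(=O)OCC | intermediate
28 | (6R,7S,8S,9R)-macrolactone with C14–OTBS and C15–OTBDPS | C=C1C(=O)O[C@@H]2/C=C(/CO[Si](c3ccccc3)(c3ccccc3)C(C)(C)C)CC/C=C(/CO[Si](C)(C)C(C)(C)C)[C@@H](OC(=O)[C@H](C)CC)[C@@H](OC(=O)/C(C)=C\C)[C@@H]12 | intermediate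
29 | macrolactone with C14–OH and C15–OTBDPS | C=C1C(=O)O[C@@H]2/C=C(/CO[Si](c3ccccc3)(c3ccccc3)C(C)(C)C)CC/C=C(/CO)[C@@H](OC(=O)[C@H](C)CC)[C@@H](OC(=O)/C(C)=C\C)[C@@H]12 | intermediate
30 | macrolactone with C14 = CHO and C15–OTBDPS | C=C1C(=O)O[C@@H]2/C=C(/CO[Si](c3ccccc3)(c3ccccc3)C(C)(C)C)CC/C=C(/C=O)[C@@H](OC(=O)[C@H](C)CC)[C@@H](OC(=O)/C(C)=C\C)[C@@H]12 | intermediate
31 | CNP0290361.1 | C=C1C(=O)O[C@@H]2/C=C(/CO)CC/C=C(/C=O)[C@@H](OC(=O)[C@H](C)CC)[C@@H](OC(=O)/C(C)=C\C)[C@@H]12 | target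

**Step count.** 18 steps in total. The longest linear sequence is 14 steps (1–4, 8–10, 12–18); steps 5–7 and step 11 are side branches.

**Steps most likely to fail**

Step 15 (ring closure). Three things can go wrong: the 2-(silylmethyl)enoate is a weak nucleophile; the C1=C10 olefin could attack the activated enal in a neral-type six-ring Prins closure, although it is deactivated by two allylic C–O bonds; and the C6/C7 relationship rests on a transition-state argument. The fallback closes the same bond by a chromium(II) Barbier (Nozaki–Hiyama-type) allylation through a closed transition state, run before the angelate is in place so that the allylmetal carries no δ-acyloxy leaving group. It sets out from 22. PPTS in MeOH/CH2Cl2 at 0 °C removes only the primary TES ether to give the C6 allylic alcohol F1. MnO2 oxidises only that primary allylic alcohol to the hydroxy enal F2. NBS (propylene oxide, CH2Cl2, −78 °C) converts the allylsilane by SE2′ bromodesilylation into the allylic bromide F3. CrCl2 in THF at 1 mM generates the allylchromium, which adds to the aldehyde and lactonises to the 8-hydroxy lactone F4. Angeloylation as in step 13 then comes back to the route at 28.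

Step 8 (hydroboration of the cross-conjugated triene, then Suzuki coupling). 9-BBN may not discriminate cleanly within the triene, or may form allylboranes. The fallback builds C2–C3 from the left fragment instead and makes the C1=C10 olefin by carbocupration. It sets out from 13. Iodine–lithium exchange (t-BuLi, Et2O, −78 °C) and ethylene oxide/BF3·OEt2 give the homoallylic alcohol F5. I2/PPh3/imidazole gives the primary iodide F6. t-BuLi, CuBr·SMe2 and ethyl propiolate (syn carbocupration), then I2 with retention, give the (Z)-iodo ester F7. DIBAL-H gives the iodo alcohol F8. TBSCl gives the silyl ether F9. Stille coupling of F9 with 7 as in step 4 comes back to the route at 15.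

Step 12 (one-pot oxidation/Wittig on the acyloxy diol). The C9 ester may migrate to O8 or O7, the α-hydroxy aldehyde may be unstable, or the hindered ylide may react slowly. The fallback olefinates before the epoxide is opened, so that no 1,2-diol or α-hydroxy aldehyde is formed. It sets out from 16. SO3·pyridine/DMSO/iPr2NEt gives the epoxy aldehyde F10. Wittig reaction with 20 gives the epoxy enoate F11. Acid 17 with a catalytic Lewis acid (Cu(OTf)2, CH2Cl2, −40 °C) then opens the epoxide at C9 with inversion; C9 is allylic to the electron-rich C1=C10 olefin, whereas C8 is deactivated by the enoate. This comes back to the route at 22.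

**Further compounds**

F1 | step 15 | C6 allylic alcohol (22 without TES) | OC/C=C(/CO[Si](c1ccccc1)(c1ccccc1)C(C)(C)C)CC/C=C(/CO[Si](C)(C)C(C)(C)C)[C@@H](OC(=O)[C@H](C)CC)[C@@H](O)/C=C(\C[Si](C)(C)C)C(=O)OCC
F2 | step 15 | hydroxy enal (C6 = CHO; C8–OH free) | O=C/C=C(/CO[Si](c1ccccc1)(c1ccccc1)C(C)(C)C)CC/C=C(/CO[Si](C)(C)C(C)(C)C)[C@@H](OC(=O)[C@H](C)CC)[C@@H](O)/C=C(\C[Si](C)(C)C)C(=O)OCC
F3 | step 15 | allylic bromide (C7–Br; C11=CH2; C7 epimers) | O=C/C=C(/CO[Si](c1ccccc1)(c1ccccc1)C(C)(C)C)CC/C=C(/CO[Si](C)(C)C(C)(C)C)[C@@H](OC(=O)[C@H](C)CC)[C@@H](O)C(Br)C(=C)C(=O)OCC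
F4 | step 15 | 8-hydroxy lactone (28 without the angeloyl group) | C=C1C(=O)O[C@@H]2/C=C(/CO[Si](c3ccccc3)(c3ccccc3)C(C)(C)C)CC/C=C(/CO[Si](C)(C)C(C)(C)C)[C@@H](OC(=O)[C@H](C)CC)[C@@H](O)[C@@H]12
F5 | step 8 | homoallylic alcohol (C2–OH) | CC[Si](CC)(CC)OC/C=C(/CO[Si](c1ccccc1)(c1ccccc1)C(C)(C)C)CCO
F6 | step 8 | primary iodide (C2–I) | CC[Si](CC)(CC)OC/C=C(/CO[Si](c1ccccc1)(c1ccccc1)C(C)(C)C)CCI
F7 | step 8 | (Z)-iodo ester (C10–I; C14 = CO2Et) | CC[Si](CC)(CC)OC/C=C(/CO[Si](c1ccccc1)(c1ccccc1)C(C)(C)C)CC/C=C(\I)C(=O)OCC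
F8 | step 8 | iodo alcohol (C14–OH) | CC[Si](CC)(CC)OC/C=C(/CO[Si](c1ccccc1)(c1ccccc1)C(C)(C)C)CC/C=C(\I)CO
F9 | step 8 | silyl ether (C14–OTBS; C10–I) | CC[Si](CC)(CC)OC/C=C(/CO[Si](c1ccccc1)(c1ccccc1)C(C)(C)C)CC/C=C(\I)CO[Si](C)(C)C(C)(C)C
F10 | step 12 | epoxy aldehyde (C7 = CHO) | CC[Si](CC)(CC)OC/C=C(/CO[Si](c1ccccc1)(c1ccccc1)C(C)(C)C)CC/C=C(/CO[Si](C)(C)C(C)(C)C)[C@@H]2O[C@H]2C=O
F11 | step 12 | epoxy enoate (allylsilane; CO2Et trans to C8) | CC[Si](CC)(CC)OC/C=C(/CO[Si](c1ccccc1)(c1ccccc1)C(C)(C)C)CC/C=C(/CO[Si](C)(C)C(C)(C)C)[C@@H]2O[C@H]2/C=C(\C[Si](C)(C)C)C(=O)OCC
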